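**Retrosynthetic overview**
1. Last step: selective di‑O‑acetylation of (13Z)‑labda‑8,13‑diene‑6β,7α,15‑triol at O‑7 and O‑15; the axial 6β‑OH stays free.
2. C12–C13: stereoretentive sp3–sp2 coupling of a 12‑iodo‑tetranorlabd‑8‑ene‑6β,7α‑diol with (Z)‑3‑iodobut‑2‑en‑1‑ol fixes the 13Z olefin.
3. Ring B oxygens: 6β‑OH by α‑face hydride reduction of a 7α‑acyloxy‑8‑en‑6‑one; the key disconnection is C7–O, made by a [3,3] N‑to‑C acyloxy shift in the dienamine of a 7‑en‑6‑one, which also moves the double bond to C8=C9.
4. The 7‑en‑6‑one comes from allylic oxidation of the Δ7 olefin, reached from the 8(17)‑olefin obtained by opening and dehydrating (+)‑sclareolide.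
5. Ring order: no ring is built; rings A and B come intact from sclareolide, and only its lactone ring is opened.

Assumption: the target is read as (13Z)‑7α,15‑diacetoxylabda‑8,13‑dien‑6β‑ol of the normal labdane series (5S,6S,7S,10S; labdane numbering used throughout), and common reagents, ligands and the surfactant are bought.

**Route**

Step 1
Reactants: 1 (+)-sclareolide
Product: 3 methyl 8α-hydroxy-13,14,15,16-tetranorlabdan-12-oate, via potassium 8α-hydroxy-carboxylate 2 (not isolated)
Conditions: KOH, MeOH–H2O, reflux; evaporate; then MeI, DMF, rt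
Reagents that add atoms: potassium hydroxide [K+].[OH-]; iodomethane CI
Why: Saponification of the γ‑lactone followed by SN2 O‑methylation of the carboxylate in DMF traps the tertiary hydroxy acid as its methyl ester before it can relactonise, and no stereocentre is touched.

Step 2
Reactants: 3 methyl 8α-hydroxy-13,14,15,16-tetranorlabdan-12-oate
Product: 4 methyl 13,14,15,16-tetranorlabd-8(17)-en-12-oate
Conditions: SOCl2, pyridine, CH2Cl2, −78 °C
Reagents that add atoms: none
Why: E2‑type dehydration through the chlorosulfite: the equatorial 8α‑oxygen has no anti‑periplanar ring hydrogen, so a C‑17 methyl hydrogen is lost and the exocyclic 8(17)‑olefin is the main product, as expected for sclareolide‑derived 8α‑ols at low temperature.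

Step 3
Reactants: 4 methyl 13,14,15,16-tetranorlabd-8(17)-en-12-oate
Product: 5 methyl 13,14,15,16-tetranorlabd-7-en-12-oate
Conditions: RhCl3·3H2O (5 mol %), i-PrOH, 80 °C
Reagents that add atoms: none
Why: Transition‑metal olefin isomerisation by Rh–H addition and β‑hydride elimination moves the exocyclic double bond into the ring toward the accessible C‑7 methylene (the tertiary C9–H next to quaternary C‑10 should react much more slowly), giving the trisubstituted Δ7 olefin with C‑9 untouched.

Step 4
Reactants: 5 methyl 13,14,15,16-tetranorlabd-7-en-12-oate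
Product: 6 methyl 6-oxo-13,14,15,16-tetranorlabd-7-en-12-oate
Conditions: CrO3, 3,5-dimethylpyrazole, CH2Cl2, −20 °C
Reagents that add atoms: chromium trioxide O=[Cr](=O)=O
Why: Allylic oxidation of the ring CH2 at C‑6 with CrO3·3,5‑dimethylpyrazole (hexavalent chromium, Salmond‑type) gives the conjugated 7‑en‑6‑one, as expected for drim‑7‑enes, and no stereocentre is changed.

Step 5
Reactants: 6 methyl 6-oxo-13,14,15,16-tetranorlabd-7-en-12-oate
Product: 9 methyl 7α-benzoyloxy-6-oxo-13,14,15,16-tetranorlabd-8-en-12-oate, via N-benzoyloxy-N-methyl dienamine 7 (not isolated), via 7α-benzoyloxy N-methylimine 8 (not isolated)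
Conditions: MeNH(OBz)·HCl (1.5 equiv), DMSO, 60 °C; then H2O
Reagents that add atoms: N-methyl-O-benzoylhydroxylamine hydrochloride CNOC(=O)c1ccccc1.Cl; water O
Why: Proposed new method: the enone condenses with the N‑methyl‑O‑benzoylhydroxylamine salt to an iminium that tautomerises toward C‑9 (enamine formation toward C‑5 would give a badly strained tetrasubstituted ring‑fusion enamine), and the N‑benzoyloxy dienamine then undergoes a concerted six‑centre [3,3] shift that forms the C7–O bond at the α‑carbon only (delivery to C‑9 would need a thermally forbidden eight‑centre, eight‑electron array), on the open α‑face away from the β‑axial C‑19 and C‑20 methyls (the pseudoaxial 7α epimer is also the one favoured by allylic strain against the C‑17 methyl), leaving the double bond at C8=C9 before the imine is hydrolysed; the closest known reaction is the α‑acyloxylation of saturated ketones with N‑alkyl‑O‑acylhydroxylamine salts through an enamine [3,3] rearrangement, which has not been shown in this vinylogous, deconjugative sense.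

Step 6
Reactants: 9 methyl 7α-benzoyloxy-6-oxo-13,14,15,16-tetranorlabd-8-en-12-oate
Product: 10 13,14,15,16-tetranorlabd-8-ene-6β,7α,12-triol
Conditions: LiAlH4 (3 equiv), THF, −78 → 0 °C; then H2O, aq NaOH
Reagents that add atoms: none
Why: Hydride reduction of ketone, benzoate and methyl ester in one operation; hydride reaches the C‑6 carbonyl from the α‑face because the β‑face is blocked by the syn‑axial C‑19 and C‑20 methyls, which sets the axial 6β‑alcohol trans to the 7α‑oxygen.

Step 7
Reactants: 10 13,14,15,16-tetranorlabd-8-ene-6β,7α,12-triol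
Product: 11 12-iodo-13,14,15,16-tetranorlabd-8-ene-6β,7α-diol
Conditions: I2, PPh3, imidazole, CH2Cl2, 0 °C
Reagents that add atoms: iodine II
Why: Appel‑type iodination is selective for the unhindered primary alcohol over the hindered allylic 7α‑OH and the axial 6β‑OH, and cyclic ether formation is impossible because C‑7 and C‑11 are trans across the tetrasubstituted double bond.

Step 8
Reactants: 12 but-2-yn-1-ol
Product: 14 (Z)-3-iodobut-2-en-1-ol, via cyclic alkenylaluminate 13 (not isolated)
Conditions: NaAlH2(OCH2CH2OMe)2, THF, 0 °C → rt; then I2, THF, −78 °C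
Reagents that add atoms: iodine II
Why: Hydroxyl‑directed trans‑hydroalumination of the propargylic alcohol places aluminium on C‑3 cis to the carbinol carbon in a five‑membered alanate, and iododealumination with retention gives the Z‑iodide.

Step 9
Reactants: 11 12-iodo-13,14,15,16-tetranorlabd-8-ene-6β,7α-diol; 14 (Z)-3-iodobut-2-en-1-ol
Product: 16 (13Z)-labda-8,13-diene-6β,7α,15-triol, via alkylzinc iodide 15 (not isolated)
Conditions: Zn dust, TMEDA, PdCl2[P(t-Bu)2(C6H4-4-NMe2)]2 (2 mol %), 2 wt % TPGS-750-M/H2O, rt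
Reagents that add atoms: none
Why: Negishi‑type sp3–sp2 cross‑coupling in aqueous micelles: zinc inserts into the primary C–I bond and the resulting RZnI transfers its alkyl group to the alkenyl–Pd–I species formed from 14 with retention of the Z geometry, while the free hydroxyls are tolerated in water.

Step 10
Reactants: 16 (13Z)-labda-8,13-diene-6β,7α,15-triol
Product: 17 (13Z)-7α,15-diacetoxylabda-8,13-dien-6β-ol
Conditions: Ac2O, pyridine, CH2Cl2, 0 °C → rt
Reagents that add atoms: acetic anhydride CC(=O)OC(C)=O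
Why: Acylation of the primary allylic 15‑OH and the secondary allylic 7α‑OH, whereas the axial 6β‑OH, 1,3‑diaxial to the C‑19 and C‑20 methyls, is not acetylated without DMAP (as with the 6β‑OH of forskolin‑type labdanes), and the trans‑diaxial arrangement rules out acyl migration.

**Compound list**
1 | (+)-sclareolide (8α,12-olide; 5α-H, 9α-H, 10β-CH3) | CC1(C)CCC[C@@]2(C)[C@H]1CC[C@@]3(C)OC(=O)C[C@H]23 | starting material
2 | potassium 8α-hydroxy-13,14,15,16-tetranorlabdan-12-oate | [K+].[O-]C(=O)C[C@H]1[C@](C)(O)CC[C@H]2C(C)(C)CCC[C@]12C | intermediate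
3 | methyl 8α-hydroxy-13,14,15,16-tetranorlabdan-12-oate | COC(=O)C[C@H]1[C@](C)(O)CC[C@H]2C(C)(C)CCC[C@]12C | intermediate
4 | methyl 13,14,15,16-tetranorlabd-8(17)-en-12-oate | COC(=O)C[C@H]1C(=C)CC[C@H]2C(C)(C)CCC[C@]12C | intermediate
5 | methyl 13,14,15,16-tetranorlabd-7-en-12-oate | COC(=O)C[C@H]1C(C)=CC[C@H]2C(C)(C)CCC[C@]12C | intermediate
6 | methyl 6-oxo-13,14,15,16-tetranorlabd-7-en-12-oate | COC(=O)C[C@H]1C(C)=CC(=O)[C@H]2C(C)(C)CCC[C@]12C | intermediate
7 | methyl 6-[benzoyloxy(methyl)amino]-13,14,15,16-tetranorlabda-6,8-dien-12-oate | COC(=O)CC1=C(C)C=C(N(C)OC(=O)c3ccccc3)[C@H]2C(C)(C)CCC[C@]12C | intermediate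
8 | methyl 7α-benzoyloxy-6-(methylimino)-13,14,15,16-tetranorlabd-8-en-12-oate | COC(=O)CC1=C(C)[C@H](OC(=O)c3ccccc3)C(=NC)[C@H]2C(C)(C)CCC[C@]12C | intermediate
9 | methyl 7α-benzoyloxy-6-oxo-13,14,15,16-tetranorlabd-8-en-12-oate | COC(=O)CC1=C(C)[C@H](OC(=O)c3ccccc3)C(=O)[C@H]2C(C)(C)CCC[C@]12C | intermediate
10 | 13,14,15,16-tetranorlabd-8-ene-6β,7α,12-triol | OCCC1=C(C)[C@H](O)[C@@H](O)[C@H]2C(C)(C)CCC[C@]12C | intermediate
11 | 12-iodo-13,14,15,16-tetranorlabd-8-ene-6β,7α-diol | ICCC1=C(C)[C@H](O)[C@@H](O)[C@H]2C(C)(C)CCC[C@]12C | intermediate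
12 | but-2-yn-1-ol | CC#CCO | starting material
13 | sodium cyclic alkenylaluminate (five-membered O–Al–C(CH3)=CH–CH2 ring, two 2-methoxyethoxy groups on Al) | [Na+].CC1=CCO[Al-]1(OCCOC)OCCOC | intermediate
14 | (Z)-3-iodobut-2-en-1-ol | C/C(I)=C/CO | intermediate
15 | alkylzinc iodide of 11 (12-iodozincio-13,14,15,16-tetranorlabd-8-ene-6β,7α-diol) | I[Zn]CCC1=C(C)[C@H](O)[C@@H](O)[C@H]2C(C)(C)CCC[C@]12C | intermediate
16 | (13Z)-labda-8,13-diene-6β,7α,15-triol | OC/C=C(/C)CCC1=C(C)[C@H](O)[C@@H](O)[C@H]2C(C)(C)CCC[C@]12C | intermediate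
17 | (13Z)-7α,15-diacetoxylabda-8,13-dien-6β-ol (CNP0415913.2) | CC(=O)OC/C=C(/C)CCC1=C(C)[C@H](OC(C)=O)[C@@H](O)[C@H]2C(C)(C)CCC[C@]12C | target

**Step count**
Total steps: 10. Longest linear sequence: 9 (steps 1–7, 9, 10); step 8 is the side branch.

**Steps most likely to fail**

Step 5 (the proposed new step). Condensation at the hindered, conjugated C‑6 carbonyl may be slow, and an exocyclic C8=C17 dienamine would give the 8(17)‑ene isomer. The fallback uses known chemistry, sets out from 6 and comes back at 10. Treat 6 with KN(SiMe3)2 in THF (−78 → 0 °C, equilibration to the endocyclic dienolate) to form the potassium dienolate of 6 F1. Hydroxylate it at the α‑carbon from the α‑face with 2‑(phenylsulfonyl)‑3‑phenyloxaziridine at −78 °C to give methyl 7α‑hydroxy‑6‑oxo‑13,14,15,16‑tetranorlabd‑8‑en‑12‑oate F2. Reduce it with LiAlH4 as in step 6 to reach 10.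

Step 3. The isomerisation may run on to the tetrasubstituted Δ8 olefin or toward the ester. The fallback sets out from 4 and comes back at 5. SeO2 (cat.) and t‑BuOOH in CH2Cl2 hydroxylate the exocyclic olefin at the axial allylic position to methyl 7α‑hydroxy‑13,14,15,16‑tetranorlabd‑8(17)‑en‑12‑oate F3. Mitsunobu reaction with 2‑nitrobenzenesulfonylhydrazide (PPh3, DEAD, THF, −30 °C) gives, with inversion, methyl 7β‑[1‑(2‑nitrophenylsulfonyl)hydrazinyl]‑13,14,15,16‑tetranorlabd‑8(17)‑en‑12‑oate F4. On warming this loses the sulfinic acid to methyl 7β‑diazenyl‑13,14,15,16‑tetranorlabd‑8(17)‑en‑12‑oate F5, whose retro‑ene loss of nitrogen delivers hydrogen to C‑17 and gives 5 regiospecifically (Myers reductive transposition).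

Step 9. The alkylzinc may be protonated in water or homocouple, which wastes the advanced iodide. The fallback sets out from 11 and 14 and comes back at 16. It is a nickel‑catalysed reductive cross‑electrophile coupling (NiBr2(MeOCH2CH2OMe) 10 mol %, 4,4′‑di‑tert‑butyl‑2,2′‑bipyridine, Mn powder, NaI, DMA, rt, excess 14). It joins the two iodides through an alkyl radical and an alkenyl–Ni species without any organozinc and tolerates the free hydroxyls; it makes no new compound (F0).

**Further compounds**
F1 | step 5 | potassium dienolate of 6 (potassium 12-methoxy-12-oxo-13,14,15,16-tetranorlabda-6,8-dien-6-olate) | [K+].COC(=O)CC1=C(C)C=C([O-])[C@H]2C(C)(C)CCC[C@]12C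
F2 | step 5 | methyl 7α-hydroxy-6-oxo-13,14,15,16-tetranorlabd-8-en-12-oate | COC(=O)CC1=C(C)[C@H](O)C(=O)[C@H]2C(C)(C)CCC[C@]12C
F3 | step 3 | methyl 7α-hydroxy-13,14,15,16-tetranorlabd-8(17)-en-12-oate | COC(=O)C[C@H]1C(=C)[C@H](O)C[C@H]2C(C)(C)CCC[C@]12C
F4 | step 3 | methyl 7β-[1-(2-nitrophenylsulfonyl)hydrazinyl]-13,14,15,16-tetranorlabd-8(17)-en-12-oate | COC(=O)C[C@H]1C(=C)[C@@H](N(N)S(=O)(=O)c3ccccc3[N+](=O)[O-])C[C@H]2C(C)(C)CCC[C@]12C
F5 | step 3 | methyl 7β-diazenyl-13,14,15,16-tetranorlabd-8(17)-en-12-oate | COC(=O)C[C@H]1C(=C)[C@@H](N=N)C[C@H]2C(C)(C)CCC[C@]12C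
F0 | step 9 | none | none
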